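**Retrosynthetic overview**
1. The target ⇐ O‑demethylation of the all‑cis hexamethyl ether ⇐ syn‑hydrogenation of the tetrasubstituted enone C=C of a (1S)‑1‑aryl‑2‑aryl‑3‑aroyl‑1H‑indene, anti to the aryl group on its single stereocentre (sets the ketone α‑carbon and the adjacent carbon).
2. Key disconnection: the bond between that stereocentre and its 4‑oxyaryl group, made by copper‑catalysed enantioselective radical‑relay C–H arylation (indenyl radical + aryl–copper) of the achiral 2‑aryl‑3‑aroyl‑1H‑indene.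
3. 3‑Aroylindene ⇐ one‑pot enol triflation/carbonylative Suzuki coupling of 2‑aryl‑4,6‑dimethoxyindan‑1‑one ⇐ methylenation/Nazarov cyclisation of the symmetrical deoxybenzoin.
4. Deoxybenzoin ⇐ hydration of bis(3,5‑dimethoxyphenyl)acetylene ⇐ double Sonogashira coupling of 1‑bromo‑3,5‑dimethoxybenzene (from resorcinol by methylation, then meta C–H borylation/bromination); the arylboronic acid comes from anisole.
5. Ring order: the arene rings are bought; the five‑membered ring (ring B) is the only ring formed, closed onto ring A in the Nazarov step.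

Assumption: the SMILES is read literally, i.e. (1R,2R,3R) with the C1 aroyl, C2 aryl and C3 aryl groups all cis (indane numbering: C1 carries the ketone side chain, ring A is the fused resorcinol ring).

**Route**

Step 1
Reactants: 1 resorcinol
Product: 2 1,3-dimethoxybenzene
Conditions: Me2SO4 (2.3 equiv), K2CO3 (3 equiv), acetone, 56 °C
Reagents that add atoms: dimethyl sulfate, COS(=O)(=O)OC
Why: Williamson O‑methylation of both phenols gives ethers that survive every later step; no stereocentre.

Step 2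
Reactants: 2 1,3-dimethoxybenzene
Product: 4 1-bromo-3,5-dimethoxybenzene, via aryl pinacol boronate 3 (not isolated)
Conditions: [Ir(OMe)(cod)]2 (0.5 mol %), 4,4′-di-tert-butyl-2,2′-bipyridine (1 mol %), B2pin2 (0.55 equiv), THF, 80 °C; then CuBr2 (3 equiv), MeOH–H2O 1:1, 80 °C
Reagents that add atoms: bis(pinacolato)diboron, CC1(C)OB(OC1(C)C)B1OC(C)(C)C(C)(C)O1 (boron of 3); CuBr2, [Cu+2].[Br-].[Br-] (bromine of 4)
Why: Sterically controlled iridium‑catalysed C–H borylation occurs only at C5, the one position with no ortho methoxy group, and CuBr2 converts the boronate to the bromide in the same flask (C–H borylation/bromodeboronation).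

Step 3
Reactants: 4 1-bromo-3,5-dimethoxybenzene (2.05 equiv); 5 ethynyltrimethylsilane (1 equiv)
Product: 8 1,2-bis(3,5-dimethoxyphenyl)ethyne, via silyl alkyne 6 (not isolated), via terminal alkyne 7 (not isolated)
Conditions: PdCl2(PPh3)2 (4 mol %), CuI (8 mol %), DBU (6 equiv), H2O (1 equiv), MeCN, 80 °C
Reagents that add atoms: none
Why: One‑pot double Sonogashira coupling in which DBU/water unmasks the silyl alkyne in situ, giving the symmetrical diarylalkyne.

Step 4
Reactants: 8 1,2-bis(3,5-dimethoxyphenyl)ethyne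
Product: 9 1,2-bis(3,5-dimethoxyphenyl)ethan-1-one
Conditions: CF3SO3H (20 mol %), H2O (3 equiv), CF3CH2OH, 60 °C
Reagents that add atoms: water, O
Why: Brønsted acid‑catalysed alkyne hydration; the alkyne is symmetrical, so only one ketone can form.

Step 5
Reactants: 9 1,2-bis(3,5-dimethoxyphenyl)ethan-1-one; 10 formaldehyde (as paraformaldehyde, 3 equiv)
Product: 12 2-(3,5-dimethoxyphenyl)-4,6-dimethoxy-2,3-dihydro-1H-inden-1-one (racemic), via alpha-methylene ketone 11 (not isolated)
Conditions: (CH2O)n, i-Pr2NH2·O2CCF3 (1 equiv), CF3CO2H (10 mol %), THF, 65 °C; then solvent switch, CH3SO3H (2 equiv), CH2Cl2, 0 → 23 °C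
Reagents that add atoms: none
Why: Mannich‑type α‑methylenation (condensation with loss of water) gives the aryl vinyl ketone, which closes ring B by acid‑promoted Nazarov cyclisation at the arene position ortho/para to the two methoxy groups; the racemic stereocentre is erased in step 8.

Step 6
Reactants: 13 anisole
Product: 14 1-bromo-4-methoxybenzene
Conditions: NBS (1.0 equiv), MeCN, 23 °C
Reagents that add atoms: N-bromosuccinimide, O=C1CCC(=O)N1Br
Why: Electrophilic aromatic bromination, para‑selective for anisole.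

Step 7
Reactants: 14 1-bromo-4-methoxybenzene
Product: 17 (4-methoxyphenyl)boronic acid, via Grignard reagent 15 (not isolated), via dimethyl boronate 16 (not isolated)
Conditions: Mg, THF, 50 °C; B(OMe)3, −78 → 23 °C; 1 M HCl
Reagents that add atoms: magnesium, [Mg] (in 15); trimethyl borate, COB(OC)OC; water, O
Why: Grignard formation, borylation with trimethyl borate and hydrolysis, the standard arylboronic acid synthesis.

Step 8
Reactants: 12 2-(3,5-dimethoxyphenyl)-4,6-dimethoxy-2,3-dihydro-1H-inden-1-one; 17 (4-methoxyphenyl)boronic acid (1.3 equiv); 18 carbon monoxide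
Product: 21 [2-(3,5-dimethoxyphenyl)-5,7-dimethoxy-1H-inden-3-yl](4-methoxyphenyl)methanone, via potassium enolate 19 (not isolated), via enol triflate 20 (not isolated)
Conditions: KN(SiMe3)2 (1.05 equiv), THF, −78 °C; PhNTf2 (1.1 equiv), −78 → 0 °C; then Pd(dppf)Cl2 (5 mol %), 17, K2CO3 (3 equiv), H2O (5 equiv), CO (3 atm), 70 °C
Reagents that add atoms: KN(SiMe3)2, C[Si](C)(C)[N-][Si](C)(C)C.[K+] (potassium of 19); N-phenylbis(trifluoromethanesulfonimide), O=S(=O)(N(c1ccccc1)S(=O)(=O)C(F)(F)F)C(F)(F)F (triflyl group of 20)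
Why: The ketone has a single α‑hydrogen, so one enol triflate forms, and carbonylative Suzuki–Miyaura coupling (oxidative addition, CO insertion, transmetalation, reductive elimination) installs the aroyl group in the same flask; the product is achiral (ring CH2).

Step 9
Reactants: 21 [2-(3,5-dimethoxyphenyl)-5,7-dimethoxy-1H-inden-3-yl](4-methoxyphenyl)methanone; 17 (4-methoxyphenyl)boronic acid (2 equiv)
Product: 22 [(1S)-2-(3,5-dimethoxyphenyl)-5,7-dimethoxy-1-(4-methoxyphenyl)-1H-inden-3-yl](4-methoxyphenyl)methanone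
Conditions: Cu(MeCN)4PF6 (10 mol %), 2,2′-(propane-2,2-diyl)bis(4-tert-butyl-4,5-dihydro-1,3-oxazole) (12 mol %; ligand antipode fixed by screening to give 1S), (PhSO2)2NF (1.5 equiv), PhCl–CH2Cl2, −10 °C, no base; rapid silica filtration and direct use
Reagents that add atoms: none
Why: Proposed new method: the sulfonimidyl radical formed from (PhSO2)2NF and monovalent copper abstracts the weakest hydrogen of 21 (the doubly benzylic/allylic CH2, vinylogous to the ketone) to give a planar 1‑aroylindenyl radical, which is trapped at its unsubstituted terminus by the chiral bis(oxazoline) aryl–copper complex (divalent copper, aryl from 17) and undergoes C–C reductive elimination from trivalent copper, so the ligand sets the 1S centre (C3 of the target) in the bond‑forming step; the closest known reactions are copper/bis(oxazoline) radical‑relay enantioselective benzylic C–H arylation with arylboronic acids and allylic C–H cyanation.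

Step 10
Reactants: 22 [(1S)-2-(3,5-dimethoxyphenyl)-5,7-dimethoxy-1-(4-methoxyphenyl)-1H-inden-3-yl](4-methoxyphenyl)methanone
Product: 23 [(1R,2R,3R)-2-(3,5-dimethoxyphenyl)-4,6-dimethoxy-3-(4-methoxyphenyl)-2,3-dihydro-1H-inden-1-yl](4-methoxyphenyl)methanone
Conditions: H2 (4 atm), 10% Pd/C, EtOAc, 23 °C
Reagents that add atoms: none
Why: Heterogeneous catalytic hydrogenation adds both hydrogens syn to the tetrasubstituted enone C=C from the face opposite the aryl group on the stereocentre of 22, so the aroyl, 3,5‑dimethoxyphenyl and 4‑methoxyphenyl groups end up all cis, (1R,2R,3R), under neutral conditions that do not enolise the new ketone α‑centre.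

Step 11
Reactants: 23 [(1R,2R,3R)-2-(3,5-dimethoxyphenyl)-4,6-dimethoxy-3-(4-methoxyphenyl)-2,3-dihydro-1H-inden-1-yl](4-methoxyphenyl)methanone
Product: 24 target
Conditions: BBr3 (12 equiv), CH2Cl2, −78 → 0 °C; cold aqueous pH 5 buffer quench
Reagents that add atoms: none
Why: Lewis acid‑mediated cleavage of the six aryl methyl ethers (each methyl leaves as MeBr) under base‑free, cold conditions with a mildly acidic quench, chosen so the epimerisable cis C1–H next to the ketone is not enolised; no stereocentre is touched.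

**Compound list**
1 | resorcinol | Oc1cccc(O)c1 | starting material
2 | 1,3-dimethoxybenzene | COc1cccc(OC)c1 | intermediate
3 | 2-(3,5-dimethoxyphenyl)-4,4,5,5-tetramethyl-1,3,2-dioxaborolane | COc1cc(OC)cc(c1)B1OC(C)(C)C(C)(C)O1 | intermediate
4 | 1-bromo-3,5-dimethoxybenzene | COc1cc(Br)cc(OC)c1 | intermediate
5 | ethynyltrimethylsilane | C#C[Si](C)(C)C | starting material
6 | [(3,5-dimethoxyphenyl)ethynyl]trimethylsilane | COc1cc(OC)cc(c1)C#C[Si](C)(C)C | intermediate
7 | 1-ethynyl-3,5-dimethoxybenzene | COc1cc(OC)cc(c1)C#C | intermediate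
8 | 1,2-bis(3,5-dimethoxyphenyl)ethyne | COc1cc(OC)cc(c1)C#Cc1cc(OC)cc(OC)c1 | intermediate
9 | 1,2-bis(3,5-dimethoxyphenyl)ethan-1-one | COc1cc(OC)cc(c1)CC(=O)c1cc(OC)cc(OC)c1 | intermediate
10 | formaldehyde (used as paraformaldehyde) | C=O | starting material
11 | 1,2-bis(3,5-dimethoxyphenyl)prop-2-en-1-one | C=C(c1cc(OC)cc(OC)c1)C(=O)c1cc(OC)cc(OC)c1 | intermediate
12 | 2-(3,5-dimethoxyphenyl)-4,6-dimethoxy-2,3-dihydro-1H-inden-1-one (racemic) | O=C1C(Cc2c(OC)cc(OC)cc12)c1cc(OC)cc(OC)c1 | intermediate
13 | anisole | COc1ccccc1 | starting material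
14 | 1-bromo-4-methoxybenzene | COc1ccc(Br)cc1 | intermediate
15 | (4-methoxyphenyl)magnesium bromide | COc1ccc([Mg]Br)cc1 | intermediate
16 | dimethyl (4-methoxyphenyl)boronate | COB(OC)c1ccc(OC)cc1 | intermediate
17 | (4-methoxyphenyl)boronic acid | COc1ccc(cc1)B(O)O | intermediate
18 | carbon monoxide | [C-]#[O+] | starting material
19 | potassium 2-(3,5-dimethoxyphenyl)-5,7-dimethoxy-1H-inden-3-olate | [K+].[O-]C1=C(Cc2c(OC)cc(OC)cc12)c1cc(OC)cc(OC)c1 | intermediate
20 | 2-(3,5-dimethoxyphenyl)-5,7-dimethoxy-1H-inden-3-yl trifluoromethanesulfonate | FC(F)(F)S(=O)(=O)OC1=C(Cc2c(OC)cc(OC)cc12)c1cc(OC)cc(OC)c1 | intermediate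
21 | [2-(3,5-dimethoxyphenyl)-5,7-dimethoxy-1H-inden-3-yl](4-methoxyphenyl)methanone | COc1ccc(cc1)C(=O)C1=C(Cc2c(OC)cc(OC)cc12)c1cc(OC)cc(OC)c1 | intermediate
22 | [(1S)-2-(3,5-dimethoxyphenyl)-5,7-dimethoxy-1-(4-methoxyphenyl)-1H-inden-3-yl](4-methoxyphenyl)methanone | COc1ccc(cc1)[C@H]1C(c2cc(OC)cc(OC)c2)=C(C(=O)c2ccc(OC)cc2)c2cc(OC)cc(OC)c12 | intermediate
23 | [(1R,2R,3R)-2-(3,5-dimethoxyphenyl)-4,6-dimethoxy-3-(4-methoxyphenyl)-2,3-dihydro-1H-inden-1-yl](4-methoxyphenyl)methanone (all-cis) | O=C(c1ccc(OC)cc1)[C@H]1c2cc(OC)cc(OC)c2[C@@H](c2ccc(OC)cc2)[C@H]1c1cc(OC)cc(OC)c1 | intermediate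
24 | [(1R,2R,3R)-2-(3,5-dihydroxyphenyl)-4,6-dihydroxy-3-(4-hydroxyphenyl)-2,3-dihydro-1H-inden-1-yl](4-hydroxyphenyl)methanone | O=C(c1ccc(O)cc1)[C@H]1c2cc(O)cc(O)c2[C@@H](c2ccc(O)cc2)[C@H]1c1cc(O)cc(O)c1 | target

**Totals**
Total step count: 11. Longest linear sequence: 9 (steps 1, 2, 3, 4, 5, 8, 9, 10, 11).

**Three steps most likely to fail**

Step 9 (enantioselective C–H arylation). The risks are amination of the electron‑rich arenes by the N–F reagent, low enantioselectivity, and further oxidation or acid‑mediated racemisation of the very acidic product 22. Fallback: set out from 21, deprotonate with LiN(SiMe3)2 (THF, −78 °C) and brominate the indenide with BrCl2C–CCl2Br to obtain racemic [1-bromo-2-(3,5-dimethoxyphenyl)-5,7-dimethoxy-1H-inden-3-yl](4-methoxyphenyl)methanone F1. A nickel‑catalysed enantioconvergent Negishi arylation (NiCl2·glyme, chiral pybox ligand, glyme, −30 °C) with (4-methoxyphenyl)zinc bromide F2, made from Grignard reagent 15 and ZnBr2, sends both enantiomers of F1 through the same indenyl radical under neutral conditions and comes back to the route at 22.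

Step 10 (hydrogenation of the hindered tetrasubstituted enone). The risks are slow reduction, loss of the stereocentre of 22 through enolisation before the alkene is saturated, and over‑reduction of the aryl ketone. Fallback: set out from 22 and carry out a Luche reduction (NaBH4, CeCl3·7H2O, MeOH–THF, −40 °C) to [(1S)-2-(3,5-dimethoxyphenyl)-5,7-dimethoxy-1-(4-methoxyphenyl)-1H-inden-3-yl](4-methoxyphenyl)methanol F3 (both carbinol epimers), whose ring C–H is no longer acidic. Hydroxyl‑assisted homogeneous hydrogenation with [Ir(cod)(PCy3)(py)]PF6 (H2, CH2Cl2), still anti to the ring aryl group, gives [(1R,2R,3R)-2-(3,5-dimethoxyphenyl)-4,6-dimethoxy-3-(4-methoxyphenyl)-2,3-dihydro-1H-inden-1-yl](4-methoxyphenyl)methanol F4, and Dess–Martin oxidation (CH2Cl2, 0 °C) comes back to the route at 23.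

Step 11 (demethylation). The risk is epimerisation of the cis C1–H next to the BBr3‑activated ketone to the more stable 1,2‑trans isomer. Fallback: set out from 23 and run the BBr3 demethylation to completion at 23 °C without regard to C1, which gives 24 together with the target's C1 epimer F5. Per‑silylation of the mixture (Me3SiOTf, Et3N, CH2Cl2, 0 °C) converts both into one heptakis(trimethylsilyl) enol ether F6. Cold protodesilylation (AcOH, THF–H2O, −40 → 0 °C) then protonates C1 from the face opposite the two cis aryl groups and frees the phenols, coming back to the route at 24.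

Further compounds
F1 | step 9 | [1-bromo-2-(3,5-dimethoxyphenyl)-5,7-dimethoxy-1H-inden-3-yl](4-methoxyphenyl)methanone (racemic) | COc1ccc(cc1)C(=O)C1=C(C(Br)c2c(OC)cc(OC)cc12)c1cc(OC)cc(OC)c1
F2 | step 9 | (4-methoxyphenyl)zinc bromide | COc1ccc([Zn]Br)cc1
F3 | step 10 | [(1S)-2-(3,5-dimethoxyphenyl)-5,7-dimethoxy-1-(4-methoxyphenyl)-1H-inden-3-yl](4-methoxyphenyl)methanol (both carbinol epimers) | COc1ccc(cc1)[C@H]1C(c2cc(OC)cc(OC)c2)=C(C(O)c2ccc(OC)cc2)c2cc(OC)cc(OC)c12
F4 | step 10 | [(1R,2R,3R)-2-(3,5-dimethoxyphenyl)-4,6-dimethoxy-3-(4-methoxyphenyl)-2,3-dihydro-1H-inden-1-yl](4-methoxyphenyl)methanol (both carbinol epimers) | OC(c1ccc(OC)cc1)[C@H]1c2cc(OC)cc(OC)c2[C@@H](c2ccc(OC)cc2)[C@H]1c1cc(OC)cc(OC)c1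
F5 | step 11 | C1 epimer of the target, (1S,2R,3R) | O=C(c1ccc(O)cc1)[C@@H]1c2cc(O)cc(O)c2[C@@H](c2ccc(O)cc2)[C@H]1c1cc(O)cc(O)c1
F6 | step 11 | heptakis(trimethylsilyl) enol ether of 24 (silyl enol ether at C1 plus six aryl silyl ethers; 2S,3R; E/Z mixture) | C[Si](C)(C)OC(c1ccc(O[Si](C)(C)C)cc1)=C1c2cc(O[Si](C)(C)C)cc(O[Si](C)(C)C)c2[C@@H](c2ccc(O[Si](C)(C)C)cc2)[C@H]1c1cc(O[Si](C)(C)C)cc(O[Si](C)(C)C)c1
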